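**Retrosynthetic overview**

Labdane numbering is used: ring A = C1–C5, C10; ring B = C5–C10; C17 = methylene on C8; C18 (methyl) and C19 on C4; C20 on C10; chain C11–C16.
1. The strategy rests on ring B: its exocyclic C8=C17 methylene lies next to the chain-bearing C9, which adjoins quaternary C10. This is the pattern left when a ring A 2-siloxydiene (C7=C6–C5=C10) adds across the ester-conjugated double bond of ethyl buta-2,3-dienoate, forming C7–C8 and C9–C10.
2. The diene comes from 3-methoxybenzyl alcohol: Birch reduction, copper-catalysed asymmetric methyl addition (C4), aldol trapping and oxidation (C6, C7), enol triflate formation, Stille coupling (C20) and kinetic silylation.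
3. After the cycloaddition, the C6 enol ether sets trans C5 by kinetic protonation and the C6 oxygen is removed. The C11 ester becomes a vinyl group, which is hydroborated and coupled with 3-bromofuran-2(5H)-one (C12–C13). The C19 acetate and C20 aldehyde are set last.
4. Ring order: ring A (from the arene), ring B (Diels–Alder reaction), butenolide ring (attached preformed).

Key step: step 8

Abbreviations: TBDPS = tert-butyldiphenylsilyl, TBS = tert-butyldimethylsilyl, MOM = methoxymethyl, Sia = 3-methylbutan-2-yl.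
Remark: in step 3 the ligand enantiomer is taken to be the one that gives the (3R) centre (C4 of the target), its sense being assumed by analogy with 3-alkylcyclohex-2-enones.

**Route**

Step 1
Reactants: 1 3-methoxybenzyl alcohol
Product: 4 3-(hydroxymethyl)cyclohex-2-en-1-one, via dienyl carbinol 2 (not isolated), via deconjugated enone 3 (not isolated)
Conditions: Li, NH3 (l), t-BuOH, THF, −78 → −33 °C; NH4Cl; then 1 M HCl, THF, rt
Reagents that add atoms: water, O
Why: Birch reduction leaves the methoxy- and carbinol-bearing carbons unsaturated, and acid hydrolysis of the enol ether followed by migration of the β,γ-double bond into conjugation should give the enone; no stereocentre is formed.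

Step 2
Reactants: 4 3-(hydroxymethyl)cyclohex-2-en-1-one
Product: 5 3-(TBDPS-oxymethyl)cyclohex-2-en-1-one
Conditions: TBDPSCl, imidazole, CH2Cl2, rt
Reagents that add atoms: tert-butyl(chloro)diphenylsilane, CC(C)(C)[Si](Cl)(c1ccccc1)c1ccccc1
Why: Imidazole-promoted silyl ether formation protects the future C19 oxygen with a bulky group that is stable to organometallic reagents, base and heat.

Step 3
Reactants: 5 3-(TBDPS-oxymethyl)cyclohex-2-en-1-one; 6 trimethylaluminium; 7 acetaldehyde
Product: 9 (3R)-2-(1-hydroxyethyl)-3-methyl-3-(TBDPS-oxymethyl)cyclohexan-1-one, via dimethylaluminium enolate 8 (not isolated)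
Conditions: Me3Al, Cu(O2CC4H3S) (cat.), Ph2P–N[CH(CH3)(2-naphthyl)]2 (chiral ligand, cat.), Et2O, −30 °C; then 7, −78 °C; aq. NH4Cl
Reagents that add atoms: none
Why: Copper-catalysed asymmetric conjugate addition of Me3Al to the β,β-disubstituted enone should set the C4 quaternary centre under ligand control, and the regiodefined aluminium enolate is trapped at C5 by aldol addition to acetaldehyde; the two further centres formed are erased in steps 4 and 5.

Step 4
Reactants: 9 (3R)-2-(1-hydroxyethyl)-3-methyl-3-(TBDPS-oxymethyl)cyclohexan-1-one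
Product: 10 (3R)-2-acetyl-3-methyl-3-(TBDPS-oxymethyl)cyclohexan-1-one
Conditions: Dess–Martin periodinane, CH2Cl2, 0 °C → rt
Reagents that add atoms: none
Why: Dess–Martin oxidation of the secondary β-hydroxy ketone should give the β-diketone without touching the silyl ether.

Step 5
Reactants: 10 (3R)-2-acetyl-3-methyl-3-(TBDPS-oxymethyl)cyclohexan-1-one
Product: 11 (3R)-2-acetyl-3-methyl-3-(TBDPS-oxymethyl)cyclohex-1-en-1-yl trifluoromethanesulfonate
Conditions: NaH, THF, 0 °C; then PhNTf2, 0 °C → rt
Reagents that add atoms: N-phenylbis(trifluoromethanesulfonimide), O=S(=O)(N(c1ccccc1)S(=O)(=O)C(F)(F)F)C(F)(F)F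
Why: Enol triflate formation from the β-diketone enolate should occur on the ring oxygen, because the endocyclic C5=C10 alkene lets the acetyl group twist away from the C4 quaternary centre, whereas the exocyclic isomer would suffer allylic strain.

Step 6
Reactants: 11 (3R)-2-acetyl-3-methyl-3-(TBDPS-oxymethyl)cyclohex-1-en-1-yl trifluoromethanesulfonate; 12 tributyl[(methoxymethoxy)methyl]stannane
Product: 13 1-[(6R)-2-(MOM-oxymethyl)-6-methyl-6-(TBDPS-oxymethyl)cyclohex-1-en-1-yl]ethan-1-one
Conditions: Pd(PPh3)4 (cat.), LiCl, CuI (cat.), 1,4-dioxane, 95 °C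
Reagents that add atoms: none
Why: Stille coupling of the electron-poor enol triflate with the α-alkoxymethylstannane transfers the activated CH2OMOM group in preference to butyl and places C20 on C10; the protected carbinol is used because a free cis-γ-hydroxy enone would cyclise to a furan.

Step 7
Reactants: 13 1-[(6R)-2-(MOM-oxymethyl)-6-methyl-6-(TBDPS-oxymethyl)cyclohex-1-en-1-yl]ethan-1-one
Product: 14 ring A 2-siloxydiene, tert-butyl({1-[(6R)-2-(MOM-oxymethyl)-6-methyl-6-(TBDPS-oxymethyl)cyclohex-1-en-1-yl]ethenyl}oxy)dimethylsilane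
Conditions: LiN(iPr)2, THF, −78 °C; then TBSCl, DMPU, −78 → −20 °C
Reagents that add atoms: tert-butyl(chloro)dimethylsilane, CC(C)(C)[Si](C)(C)Cl
Why: Kinetic deprotonation of the methyl ketone at its methyl group and O-silylation (silyl enol ether formation) should give the cross-conjugated diene, γ-deprotonation being disfavoured because the acetyl group is twisted out of conjugation.

Step 8
Reactants: 14 ring A 2-siloxydiene; 15 ethyl buta-2,3-dienoate
Product: 16 ethyl (1R,5R,8aR)-4-(TBS-oxy)-8a-(MOM-oxymethyl)-5-methyl-2-methylidene-5-(TBDPS-oxymethyl)-1,2,3,5,6,7,8,8a-octahydronaphthalene-1-carboxylate (ring B silyl enol ether with C17 methylene and C11 ester)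
Conditions: 15 (excess), BHT (cat.), PhMe, 120 °C, sealed tube
Reagents that add atoms: none
Why: The diene C7=C6(OTBS)–C5=C10 and the ester-conjugated C8=C9 bond of the allene combine in a one-step, normal-demand [4+2] cycloaddition (intermolecular Diels–Alder reaction) in which bonding of the electron-rich C7 to the electrophilic central allene carbon C8 runs ahead of C10–C9 bonding, while the remote allene double bond takes no part and remains as the C17 methylene. The closest known reaction types are cycloadditions of 1-(1-siloxyvinyl)cyclohexenes and of 2,6,6-trimethyl-1-vinylcyclohexene with acetylenic esters, which tolerate a fully substituted diene terminus, and additions of allenic esters at their conjugated double bond. Ring B is closed as a six-membered carbocycle by bimolecular annulation of the two dienophile carbons onto the four-carbon diene anchored on ring A, without a tether. C10 is set by diene-face selectivity: the CH2OTBDPS group on C4 should sit pseudoaxial to avoid the C6 siloxy group, so the dienophile adds to the methyl-bearing face and C20 is pushed cis to C19. C9 is set by the exo placement of the ester, away from the C4 and C6 substituents beneath the diene, which leaves C11 cis to C20; being α to the ester, C9 stays correctable at compound 21 by kinetic protonation of its dienolate anti to axial C20. The step needs regio-, site- and face-selectivity, secured by the siloxy group (largest HOMO coefficient at C7), by the ester conjugation of the proximal allene bond and by the C4 stereocentre; heat and a rod-shaped, unhindered dienophile are chosen because the C4 and C10 substituents twist the diene out of planarity.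

Step 9
Reactants: 16 ring B silyl enol ether
Product: 18 ethyl (1R,4aR,5R,8aS)-8a-(MOM-oxymethyl)-5-methyl-2-methylidene-4-oxo-5-(TBDPS-oxymethyl)decahydronaphthalene-1-carboxylate (trans-fused C6 ketone), via C6 enol 17 (not isolated)
Conditions: Bu4NF, AcOH, THF, −40 → 0 °C
Reagents that add atoms: none
Why: Fluoride cleavage of the silyl enol ether and kinetic C-protonation of the enol at C5 from the face opposite the axial C19 and C20 arms should give the trans ring fusion, while the acetic acid buffer avoids base that would move the C8(17) alkene into conjugation or epimerise C9.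

Step 10
Reactants: 18 trans-fused C6 ketone
Product: 19 C6 tosylhydrazone of 18, ethyl (1R,4aR,5R,8aS)-8a-(MOM-oxymethyl)-5-methyl-2-methylidene-4-[2-(4-methylbenzenesulfonyl)hydrazinylidene]-5-(TBDPS-oxymethyl)decahydronaphthalene-1-carboxylate
Conditions: TsNHNH2, EtOH, 60 °C
Reagents that add atoms: 4-methylbenzenesulfonohydrazide, Cc1ccc(S(=O)(=O)NN)cc1
Why: Condensation of the ketone with tosylhydrazide (hydrazone formation) under near-neutral conditions activates C6 for reductive removal while the β,γ-alkene stays in place.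

Step 11
Reactants: 19 C6 tosylhydrazone
Product: 21 ethyl (1R,4aR,5R,8aS)-8a-(MOM-oxymethyl)-5-methyl-2-methylidene-5-(TBDPS-oxymethyl)decahydronaphthalene-1-carboxylate, via tosylhydrazine 20 (not isolated)
Conditions: catecholborane, CHCl3, 0 °C → rt; then NaOAc·3H2O, 60 °C
Reagents that add atoms: none
Why: Caglioti-type reduction (hydride addition to C=N, then loss of sulfinate and N2 from the diazene) should turn C6 into CH2, and since the diazene is homoallylic rather than allylic the C8(17) alkene should not migrate.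

Step 12
Reactants: 21 C11 ethyl ester
Product: 22 [(1R,4aR,5R,8aS)-8a-(MOM-oxymethyl)-5-methyl-2-methylidene-5-(TBDPS-oxymethyl)decahydronaphthalen-1-yl]methanol (C11 alcohol)
Conditions: LiAlH4, THF, 0 °C
Reagents that add atoms: none
Why: Hydride reduction of the hindered ester to the primary alcohol is non-enolising and leaves C9, the silyl ether and the MOM ether untouched.

Step 13
Reactants: 22 C11 alcohol
Product: 23 (1R,4aR,5R,8aS)-8a-(MOM-oxymethyl)-5-methyl-2-methylidene-5-(TBDPS-oxymethyl)decahydronaphthalene-1-carbaldehyde (C11 aldehyde)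
Conditions: Dess–Martin periodinane, pyridine, CH2Cl2, 0 °C
Reagents that add atoms: none
Why: Buffered Dess–Martin oxidation gives the β,γ-unsaturated aldehyde under neutral conditions that should neither epimerise C9 nor conjugate the alkene.

Step 14
Reactants: 23 C11 aldehyde
Product: 24 tert-butyl{[(1R,4aS,5R,8aR)-5-ethenyl-4a-(MOM-oxymethyl)-1-methyl-6-methylidenedecahydronaphthalen-1-yl]methoxy}diphenylsilane (C11=C12 vinyl compound)
Conditions: Ph3PCH3Br, KN(SiMe3)2, THF, 0 °C; then 23, −78 → 0 °C
Reagents that add atoms: methyltriphenylphosphonium bromide, C[P+](c1ccccc1)(c1ccccc1)c1ccccc1.[Br-]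
Why: Wittig methylenation with the salt-free ylide at low temperature should add to the aldehyde faster than it deprotonates C9, giving the vinyl group that carries C12.

Step 15
Reactants: 24 C11=C12 vinyl compound
Product: 25 [(1R,4aS,5R,8aR)-5-ethenyl-4a-(MOM-oxymethyl)-1-methyl-6-methylidenedecahydronaphthalen-1-yl]methanol (C19 alcohol)
Conditions: Bu4NF, THF, 50 °C
Reagents that add atoms: none
Why: Fluoride-mediated desilylation of the neopentyl silyl ether is done here because no base-sensitive group is present yet.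

Step 16
Reactants: 25 C19 alcohol
Product: 26 [(1R,4aS,5R,8aR)-5-ethenyl-4a-(MOM-oxymethyl)-1-methyl-6-methylidenedecahydronaphthalen-1-yl]methyl acetate (C19 acetate)
Conditions: Ac2O, pyridine, DMAP (cat.), CH2Cl2, rt
Reagents that add atoms: acetic anhydride, CC(=O)OC(C)=O
Why: Acylation of the primary alcohol installs the C19 acetate before C20 is unveiled, so that no 19,20-hemiacetal can form later.

Step 17
Reactants: 26 C19 acetate; 27 3-bromofuran-2(5H)-one
Product: 29 [(1R,4aR,5R,8aR)-4a-(MOM-oxymethyl)-1-methyl-6-methylidene-5-[2-(2-oxo-2,5-dihydrofuran-3-yl)ethyl]decahydronaphthalen-1-yl]methyl acetate, via alkylborane 28 (not isolated)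
Conditions: Sia2BH (from BH3·THF and 2-methylbut-2-ene), THF, 0 °C; then 27, PdCl2(dppf) (cat.), AsPh3, K3PO4 (aq.), DMF, rt
Reagents that add atoms: none
Why: Hydroboration with bulky disiamylborane should select the monosubstituted C11=C12 vinyl group over the 1,1-disubstituted C8(17) methylene and place boron on C12, and the primary alkyl group is then transferred in a B-alkyl Suzuki–Miyaura coupling with the α-bromobutenolide to form C12–C13.

Step 18
Reactants: 29 MOM-protected butenolide acetate
Product: 31 [(1R,4aR,5R,8aR)-4a-(hydroxymethyl)-1-methyl-6-methylidene-5-[2-(2-oxo-2,5-dihydrofuran-3-yl)ethyl]decahydronaphthalen-1-yl]methyl acetate (C20 alcohol), via bromomethyl ether 30 (not isolated)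
Conditions: Me2BBr, CH2Cl2, −78 °C; then NaHCO3 (aq.), THF
Reagents that add atoms: none
Why: Lewis-acid cleavage of the MOM acetal by bromodimethylborane at low temperature, followed by hydrolysis of the bromomethyl ether on work-up, should free the C20 alcohol without affecting the acetate, the butenolide or the alkenes.

Step 19
Reactants: 31 C20 alcohol
Product: 32 [(1R,4aR,5R,8aR)-4a-formyl-1-methyl-6-methylidene-5-[2-(2-oxo-2,5-dihydrofuran-3-yl)ethyl]decahydronaphthalen-1-yl]methyl acetate (target)
Conditions: Dess–Martin periodinane, pyridine, CH2Cl2, rt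
Reagents that add atoms: none
Why: Dess–Martin oxidation of the neopentyl C20 alcohol gives the aldehyde, which has no α-hydrogen and so cannot epimerise.

**Compound list**

1 | 3-methoxybenzyl alcohol | COc1cccc(CO)c1 | starting material
2 | (5-methoxycyclohexa-1,4-dien-1-yl)methanol | COC1=CCC=C(CO)C1 | intermediate
3 | 3-(hydroxymethyl)cyclohex-3-en-1-one | O=C1CC(CO)=CCC1 | intermediate
4 | 3-(hydroxymethyl)cyclohex-2-en-1-one | O=C1C=C(CO)CCC1 | intermediate
5 | 3-{[tert-butyl(diphenyl)silyl]oxymethyl}cyclohex-2-en-1-one | O=C1C=C(CO[Si](c2ccccc2)(c2ccccc2)C(C)(C)C)CCC1 | intermediate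
6 | trimethylaluminium | C[Al](C)C | starting material
7 | acetaldehyde | CC=O | starting material
8 | dimethylaluminium (3R)-3-{[tert-butyl(diphenyl)silyl]oxymethyl}-3-methylcyclohex-1-en-1-olate | C[Al](C)OC1=C[C@](C)(CO[Si](c2ccccc2)(c2ccccc2)C(C)(C)C)CCC1 | intermediate
9 | (3R)-3-{[tert-butyl(diphenyl)silyl]oxymethyl}-2-(1-hydroxyethyl)-3-methylcyclohexan-1-one (isomers at C2 and at the carbinol carbon) | CC(O)C1C(=O)CCC[C@@]1(C)CO[Si](c1ccccc1)(c1ccccc1)C(C)(C)C | intermediate
10 | (3R)-2-acetyl-3-{[tert-butyl(diphenyl)silyl]oxymethyl}-3-methylcyclohexan-1-one | CC(=O)C1C(=O)CCC[C@@]1(C)CO[Si](c1ccccc1)(c1ccccc1)C(C)(C)C | intermediate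
11 | (3R)-2-acetyl-3-{[tert-butyl(diphenyl)silyl]oxymethyl}-3-methylcyclohex-1-en-1-yl trifluoromethanesulfonate | CC(=O)C1=C(OS(=O)(=O)C(F)(F)F)CCC[C@@]1(C)CO[Si](c1ccccc1)(c1ccccc1)C(C)(C)C | intermediate
12 | tributyl[(methoxymethoxy)methyl]stannane | CCCC[Sn](CCCC)(CCCC)COCOC | starting material
13 | 1-[(6R)-6-{[tert-butyl(diphenyl)silyl]oxymethyl}-2-[(methoxymethoxy)methyl]-6-methylcyclohex-1-en-1-yl]ethan-1-one | CC(=O)C1=C(COCOC)CCC[C@@]1(C)CO[Si](c1ccccc1)(c1ccccc1)C(C)(C)C | intermediate
14 | tert-butyl({1-[(6R)-6-{[tert-butyl(diphenyl)silyl]oxymethyl}-2-[(methoxymethoxy)methyl]-6-methylcyclohex-1-en-1-yl]ethenyl}oxy)dimethylsilane | C=C(O[Si](C)(C)C(C)(C)C)C1=C(COCOC)CCC[C@@]1(C)CO[Si](c1ccccc1)(c1ccccc1)C(C)(C)C | intermediate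
15 | ethyl buta-2,3-dienoate | C=C=CC(=O)OCC | starting material
16 | ethyl (1R,5R,8aR)-4-{[tert-butyl(dimethyl)silyl]oxy}-5-{[tert-butyl(diphenyl)silyl]oxymethyl}-8a-[(methoxymethoxy)methyl]-5-methyl-2-methylidene-1,2,3,5,6,7,8,8a-octahydronaphthalene-1-carboxylate | C=C1CC(O[Si](C)(C)C(C)(C)C)=C2[C@](C)(CO[Si](c3ccccc3)(c3ccccc3)C(C)(C)C)CCC[C@@]2(COCOC)[C@@H]1C(=O)OCC | intermediate
17 | ethyl (1R,5R,8aR)-5-{[tert-butyl(diphenyl)silyl]oxymethyl}-4-hydroxy-8a-[(methoxymethoxy)methyl]-5-methyl-2-methylidene-1,2,3,5,6,7,8,8a-octahydronaphthalene-1-carboxylate | C=C1CC(O)=C2[C@](C)(CO[Si](c3ccccc3)(c3ccccc3)C(C)(C)C)CCC[C@@]2(COCOC)[C@@H]1C(=O)OCC | intermediate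
18 | ethyl (1R,4aR,5R,8aS)-5-{[tert-butyl(diphenyl)silyl]oxymethyl}-8a-[(methoxymethoxy)methyl]-5-methyl-2-methylidene-4-oxodecahydronaphthalene-1-carboxylate | C=C1CC(=O)[C@@H]2[C@](C)(CO[Si](c3ccccc3)(c3ccccc3)C(C)(C)C)CCC[C@@]2(COCOC)[C@@H]1C(=O)OCC | intermediate
19 | ethyl (1R,4aR,5R,8aS)-5-{[tert-butyl(diphenyl)silyl]oxymethyl}-8a-[(methoxymethoxy)methyl]-5-methyl-2-methylidene-4-[2-(4-methylbenzenesulfonyl)hydrazinylidene]decahydronaphthalene-1-carboxylate | C=C1CC(=NNS(=O)(=O)c3ccc(C)cc3)[C@@H]2[C@](C)(CO[Si](c3ccccc3)(c3ccccc3)C(C)(C)C)CCC[C@@]2(COCOC)[C@@H]1C(=O)OCC | intermediate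
20 | ethyl (1R,4aR,5R,8aS)-5-{[tert-butyl(diphenyl)silyl]oxymethyl}-8a-[(methoxymethoxy)methyl]-5-methyl-2-methylidene-4-[2-(4-methylbenzenesulfonyl)hydrazinyl]decahydronaphthalene-1-carboxylate (C4 of the ring unassigned) | C=C1CC(NNS(=O)(=O)c3ccc(C)cc3)[C@@H]2[C@](C)(CO[Si](c3ccccc3)(c3ccccc3)C(C)(C)C)CCC[C@@]2(COCOC)[C@@H]1C(=O)OCC | intermediate
21 | ethyl (1R,4aR,5R,8aS)-5-{[tert-butyl(diphenyl)silyl]oxymethyl}-8a-[(methoxymethoxy)methyl]-5-methyl-2-methylidenedecahydronaphthalene-1-carboxylate | C=C1CC[C@@H]2[C@](C)(CO[Si](c3ccccc3)(c3ccccc3)C(C)(C)C)CCC[C@@]2(COCOC)[C@@H]1C(=O)OCC | intermediate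
22 | [(1R,4aR,5R,8aS)-5-{[tert-butyl(diphenyl)silyl]oxymethyl}-8a-[(methoxymethoxy)methyl]-5-methyl-2-methylidenedecahydronaphthalen-1-yl]methanol | C=C1CC[C@@H]2[C@](C)(CO[Si](c3ccccc3)(c3ccccc3)C(C)(C)C)CCC[C@@]2(COCOC)[C@@H]1CO | intermediate
23 | (1R,4aR,5R,8aS)-5-{[tert-butyl(diphenyl)silyl]oxymethyl}-8a-[(methoxymethoxy)methyl]-5-methyl-2-methylidenedecahydronaphthalene-1-carbaldehyde | C=C1CC[C@@H]2[C@](C)(CO[Si](c3ccccc3)(c3ccccc3)C(C)(C)C)CCC[C@@]2(COCOC)[C@@H]1C=O | intermediate
24 | tert-butyl{[(1R,4aS,5R,8aR)-5-ethenyl-4a-[(methoxymethoxy)methyl]-1-methyl-6-methylidenedecahydronaphthalen-1-yl]methoxy}diphenylsilane | C=C1CC[C@@H]2[C@](C)(CO[Si](c3ccccc3)(c3ccccc3)C(C)(C)C)CCC[C@@]2(COCOC)[C@@H]1C=C | intermediate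
25 | [(1R,4aS,5R,8aR)-5-ethenyl-4a-[(methoxymethoxy)methyl]-1-methyl-6-methylidenedecahydronaphthalen-1-yl]methanol | C=C1CC[C@@H]2[C@](C)(CO)CCC[C@@]2(COCOC)[C@@H]1C=C | intermediate
26 | [(1R,4aS,5R,8aR)-5-ethenyl-4a-[(methoxymethoxy)methyl]-1-methyl-6-methylidenedecahydronaphthalen-1-yl]methyl acetate | C=C1CC[C@@H]2[C@](C)(COC(C)=O)CCC[C@@]2(COCOC)[C@@H]1C=C | intermediate
27 | 3-bromofuran-2(5H)-one | O=C1OCC=C1Br | starting material
28 | [(1R,4aR,5R,8aR)-5-{2-[bis(3-methylbutan-2-yl)boranyl]ethyl}-4a-[(methoxymethoxy)methyl]-1-methyl-6-methylidenedecahydronaphthalen-1-yl]methyl acetate | C=C1CC[C@@H]2[C@](C)(COC(C)=O)CCC[C@@]2(COCOC)[C@@H]1CCB(C(C)C(C)C)C(C)C(C)C | intermediate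
29 | [(1R,4aR,5R,8aR)-4a-[(methoxymethoxy)methyl]-1-methyl-6-methylidene-5-[2-(2-oxo-2,5-dihydrofuran-3-yl)ethyl]decahydronaphthalen-1-yl]methyl acetate | C=C1CC[C@@H]2[C@](C)(COC(C)=O)CCC[C@@]2(COCOC)[C@@H]1CCC1=CCOC1=O | intermediate
30 | [(1R,4aR,5R,8aR)-4a-[(bromomethoxy)methyl]-1-methyl-6-methylidene-5-[2-(2-oxo-2,5-dihydrofuran-3-yl)ethyl]decahydronaphthalen-1-yl]methyl acetate | C=C1CC[C@@H]2[C@](C)(COC(C)=O)CCC[C@@]2(COCBr)[C@@H]1CCC1=CCOC1=O | intermediate
31 | [(1R,4aR,5R,8aR)-4a-(hydroxymethyl)-1-methyl-6-methylidene-5-[2-(2-oxo-2,5-dihydrofuran-3-yl)ethyl]decahydronaphthalen-1-yl]methyl acetate | C=C1CC[C@@H]2[C@](C)(COC(C)=O)CCC[C@@]2(CO)[C@@H]1CCC1=CCOC1=O | intermediate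
32 | [(1R,4aR,5R,8aR)-4a-formyl-1-methyl-6-methylidene-5-[2-(2-oxo-2,5-dihydrofuran-3-yl)ethyl]decahydronaphthalen-1-yl]methyl acetate | C=C1CC[C@@H]2[C@](C)(COC(C)=O)CCC[C@@]2(C=O)[C@@H]1CCC1=CCOC1=O | target

**Step count and risks**

Total step count: 19. Longest linear sequence: 19 steps (1 to 32); the partners 6, 7, 12, 15 and 27 are commercial.

Steps most likely to fail:

1. Step 8 (Diels–Alder reaction). The C4 quaternary centre and the cis CH2OMOM group on C10 twist the diene, so cycloaddition may be slower than oligomerisation of the allenoate, and face or exo selectivity may be modest. The fallback is a stepwise anionic annulation (Michael–Michael ring closure) that sets out from enone 13. Its kinetic lithium enolate (LiN(iPr)2, THF, −78 °C) is added to the central carbon of 15 to give the open-chain keto ester ethyl 5-[(6R)-6-(TBDPS-oxymethyl)-2-(MOM-oxymethyl)-6-methylcyclohex-1-en-1-yl]-3-methylidene-5-oxopentanoate F1 as its ester dienolate. On warming, this dienolate should close ring B by intramolecular Michael addition of C9 to the enone carbon C10. Quenching with acetic acid at low temperature protonates C5 as in step 9, and the route is rejoined at ketone 18.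

2. Step 17 (hydroboration and B-alkyl coupling). The borane may also attack the C8(17) methylene, transmetalation of the hindered trialkylborane may be sluggish, and the bromobutenolide may decompose under aqueous base. The fallback is a base-free Negishi route that sets out from acetate 26. The disiamylborane adduct 28 is oxidised with NaBO3·4H2O to the C12 alcohol [(1R,4aR,5R,8aR)-5-(2-hydroxyethyl)-4a-(MOM-oxymethyl)-1-methyl-6-methylidenedecahydronaphthalen-1-yl]methyl acetate F4, which can be separated from any C17 regioisomer. An Appel reaction (I2, PPh3, imidazole) gives the iodide [(1R,4aR,5R,8aR)-5-(2-iodoethyl)-4a-(MOM-oxymethyl)-1-methyl-6-methylidenedecahydronaphthalen-1-yl]methyl acetate F5. Activated Zn in N,N-dimethylacetamide gives the alkylzinc iodide F6, and PdCl2(dppf)-catalysed Negishi coupling with 27 rejoins the route at 29.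

3. Step 10 (with step 11, removal of the C6 carbonyl). Condensation at the hindered C6 carbonyl may be slow, and prolonged heating may move the C8(17) alkene into conjugation while the ketone is present. The fallback is a radical deoxygenation that sets out from ketone 18. NaBH4 (MeOH, 0 °C) gives the C6 alcohol ethyl (1R,4aR,5R,8aS)-4-hydroxy-8a-(MOM-oxymethyl)-5-methyl-2-methylidene-5-(TBDPS-oxymethyl)decahydronaphthalene-1-carboxylate F2. 1,1'-Thiocarbonyldiimidazole with DMAP in 1,2-dichloroethane at 80 °C gives the imidazolyl thiocarbonate of that alcohol F3. Barton–McCombie reduction (Bu3SnH, AIBN, PhMe, 100 °C) rejoins the route at ester 21.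

**Further compounds**

F1 | step 8 | ethyl 5-[(6R)-6-{[tert-butyl(diphenyl)silyl]oxymethyl}-2-[(methoxymethoxy)methyl]-6-methylcyclohex-1-en-1-yl]-3-methylidene-5-oxopentanoate | C=C(CC(=O)OCC)CC(=O)C1=C(COCOC)CCC[C@@]1(C)CO[Si](c1ccccc1)(c1ccccc1)C(C)(C)C
F2 | step 10 | ethyl (1R,4aR,5R,8aS)-5-{[tert-butyl(diphenyl)silyl]oxymethyl}-4-hydroxy-8a-[(methoxymethoxy)methyl]-5-methyl-2-methylidenedecahydronaphthalene-1-carboxylate | C=C1CC(O)[C@@H]2[C@](C)(CO[Si](c3ccccc3)(c3ccccc3)C(C)(C)C)CCC[C@@]2(COCOC)[C@@H]1C(=O)OCC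
F3 | step 10 | ethyl (1R,4aR,5R,8aS)-5-{[tert-butyl(diphenyl)silyl]oxymethyl}-4-[(1H-imidazol-1-ylcarbonothioyl)oxy]-8a-[(methoxymethoxy)methyl]-5-methyl-2-methylidenedecahydronaphthalene-1-carboxylate | C=C1CC(OC(=S)n3ccnc3)[C@@H]2[C@](C)(CO[Si](c3ccccc3)(c3ccccc3)C(C)(C)C)CCC[C@@]2(COCOC)[C@@H]1C(=O)OCC
F4 | step 17 | [(1R,4aR,5R,8aR)-5-(2-hydroxyethyl)-4a-[(methoxymethoxy)methyl]-1-methyl-6-methylidenedecahydronaphthalen-1-yl]methyl acetate | C=C1CC[C@@H]2[C@](C)(COC(C)=O)CCC[C@@]2(COCOC)[C@@H]1CCO
F5 | step 17 | [(1R,4aR,5R,8aR)-5-(2-iodoethyl)-4a-[(methoxymethoxy)methyl]-1-methyl-6-methylidenedecahydronaphthalen-1-yl]methyl acetate | C=C1CC[C@@H]2[C@](C)(COC(C)=O)CCC[C@@]2(COCOC)[C@@H]1CCI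
F6 | step 17 | {2-[(1R,4aR,5R,8aR)-5-(acetyloxymethyl)-8a-[(methoxymethoxy)methyl]-5-methyl-2-methylidenedecahydronaphthalen-1-yl]ethyl}zinc iodide | C=C1CC[C@@H]2[C@](C)(COC(C)=O)CCC[C@@]2(COCOC)[C@@H]1CC[Zn]I
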